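## Structural features

The target is a 2,3-dihydro-1H-indene: a resorcinol-type benzene ring (ring A, C3a–C7a, hydroxyls at C4 and C6) fused to a cyclopentane whose three sp3 carbons carry a 4-hydroxybenzoyl group (C1), a 4-hydroxyphenyl group (C2) and a 3,5-dihydroxyphenyl group (C3). This indane numbering of the target is used for the atoms of all intermediates, whatever their systematic names. C1, C2 and C3 are contiguous stereocentres with all three substituents on the same face, (1R,2R,3R). C1–H is α to the aryl ketone and the all-cis arrangement is the less stable one, so base or Lewis acid can epimerise it; the six free phenols are oxidation-prone and should be unmasked last. The real difficulty is a crowded all-cis triad as a single enantiomer, with no heteroatom on any stereocentre to serve as a handle. The problem shrinks to one centre once it is seen that C1 and C2 can come from syn addition of hydrogen to a C1=C2 enone, steered by C3. The key step exploits two facts about ring A: C7a is its only unsubstituted position ortho to C3a, so a benzophenone with C3 as carbonyl carbon can direct a metal to C7a–H while an alkyne supplies C1 and C2 with their substituents. The C4 oxygen sits next to C3, so the tertiary C3 carbinol formed in that step is a ready precursor of an ortho-quinone methide.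

## Logic of the disconnections

17 ⇒ 16. Five aryl O–CH3 bonds are restored. The phenols would interfere with almost every earlier step, and methyl ethers come with the starting materials. Nothing is gained in skeleton, much in handling. The forward ether cleavage must leave the C1 configuration untouched.

16 ⇒ 15. The C1–H and C2–H bonds are removed to give the C1=C2 enone. Both centres then arise in one syn addition of hydrogen from the face opposite the C3 aryl group, and all-cis is the kinetic result. Two of three stereocentres disappear. The forward step needs clean face selection, no migration of the alkene and survival of the aryl ketone.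

15 ⇒ 13 (through 14). C3–H is exchanged for C3–OH. The carbinol lies next to the free C4 hydroxyl, so loss of water gives 14 with C3 as the methide carbon; the ring fixes the methide geometry and only a face has to be chosen. The last stereocentre is removed and 13 may be racemic. The forward step needs catalyst-controlled hydride delivery to C3 and must not enolise 15 afterwards. Having the ketone in place before this step means 13 holds a single stereogenic element and no ionisable benzylic carbinol.

13 ⇒ 12. The exocyclic C=O is taken back to CH–OH. A ketone at this carbon cannot pass through the annulation, because an ynone would reverse the polarisation of the alkyne. The forward oxidation must pick the allylic, benzylic alcohol beside a phenol and a tertiary alcohol.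

12 ⇒ 11. Two O–Si bonds are restored, one on the C4 oxygen and one on the carbinol oxygen. Both oxygens must be masked during the annulation. Silicon on both allows a single fluoride treatment and avoids acid while an ionisable tertiary indenol and a 4-methoxybenzylic ether are present; an acetal on the C4 oxygen would need acid for its removal.

11 ⇒ 5 + 10. The bonds C7a–C1 and C2–C3 are cut, opening the five-membered ring. Every carbon of the target is then divided between two pieces of similar size, each two steps from commercial materials. The forward step must metalate C7a–H and not the other aryl ring, insert the alkyne with its aryl-bearing carbon on the metal, and add the alkenyl–metal to a hindered, electron-rich ketone.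

5 ⇒ 4 ⇒ 3 ⇒ 1 + 2. The O–Si bond, then the O–CH3 bond next to the carbonyl and the C3–C3a bond are cut. Acylation of 1 occurs at its doubly activated position, and the chelated ortho methoxy group of 3 is cleaved in the same flask, which differentiates the C4 oxygen at no cost in steps. The forward step must stop at mono-demethylation.

10 ⇒ 9 ⇒ 8 + 7, 8 ⇒ 6. The O–Si bond and the bond between the alkyne carbon and the carbinol carbon are cut. This is a plain acetylide addition with no selectivity demand; the carbinol centre may be racemic because it later becomes a ketone.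

## Other disconnections considered

Alternative 1: The cut is C1–C2 of the five-membered ring, made together with the C3–H bond. Forward, aldehyde A2 would be cyclised by a cationic chiral bisphosphine complex of monovalent rhodium (for example [Rh(cod)2]BF4 with a BINAP-type ligand): oxidative addition of the formyl C–H bond, insertion of the 1,1-diarylethene (which fixes C3) and reductive elimination to indanone A1.
- In favour: ring and C3 stereocentre arise in one catalytic step without by-product. Setting the absolute configuration at ring formation, and needing no differentiated C4 hydroxyl (all oxygens stay methyl ethers), are points on which it is better than the chosen plan; in atom economy the two key steps are equal.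
- Against: A1 lacks the C2 aryl group and the whole aroyl unit. α-Arylation at C2, conversion of the C1 ketone into an enol sulfonate and a carbonylative cross-coupling would have to follow, and they lead into the same kind of C1=C2 enone as 15, with the same acidic C3–H and the same hydrogenation and demethylation. A2 needs a hindered cross-coupling to place a 1-arylvinyl group between a formyl and a methoxy group, and its twisted alkene is a demanding partner for hydrometalation, with decarbonylation as the competing path.
- Comparison: in structure, the alternative key step makes one ring bond and one stereocentre but only part of the skeleton, whereas step 5 makes two ring bonds and brings in every carbon but no stereocentre. In mechanism, it shuttles between monovalent and trivalent rhodium, whereas step 5 runs at constant oxidation state. In step economy, about four steps to A2 and six after A1 would be no shorter than the ten chosen.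

Alternative 2: The cut is C1–C7a, seen backwards as expansion of the five-membered ring to a six-membered α-diazo ketone. Forward, irradiation of diazonaphthalenone A4 would expel nitrogen, the ring A carbon would shift from the carbonyl carbon to the carbene carbon (Wolff rearrangement) and water would trap the ketene as indenecarboxylic acid A3.
- In favour: no metal and no reagent, tolerance of electron-rich arenes, and a product that already carries the C1 carbon at the carbonyl oxidation level with both aryl groups on C2 and C3. It is the equal of step 5 in having all ring carbons present, and better in needing no later oxidation and no silyl groups.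
- Against: A4 is a fully substituted 3,4-diarylnaphthalenone that must first be built by benzannulation and regioselective diazo transfer, so a six-membered ring is made only to be contracted. A3 has its double bond at C2=C3 and a racemic, enolisable C1, so no stereocentre of the target is set and nothing like the C3 carbinol/C4 hydroxyl pair exists for absolute control; a resolution or an asymmetric hydrogenation of a tetrasubstituted alkene would be required. The acid must also be turned into the aryl ketone.
- Comparison: the all-cis relationship could again come from hydrogenation anti to the C1 substituent, which is equal to the chosen plan. Overall the sequence would be longer and would leave enantiocontrol open.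

Alternative 3: The cuts are C1–C2 (between the α-carbon of an arylacetic acid and the anisyl-bearing carbon) and, later, C3–C3a. Forward, the dianion of A6 would open enantiopure trans-epoxide A7 at its 4-methoxybenzylic carbon with inversion, and the γ-hydroxy acid would close to lactone A5. Acid would then let the dimethoxyphenyl ring on the lactone α-carbon displace the lactone oxygen, exchanging the lactone for the indane ring with a C1 carboxylic acid.
- In favour: the absolute configuration comes stereospecifically from an epoxide that asymmetric epoxidation can supply, reagents are cheap, no transition metal is needed and all oxygens can be methyl ethers. On the source of absolute stereochemistry and on protecting-group uniformity it is better than the chosen plan, and it is equally convergent.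
- Against: The ring switch must break a C–O bond at a carbon whose cation gets no help from two meta methoxy groups, so the configuration at C3, a centre that must be kept, is uncertain; partial SN1 character in the epoxide opening would erode C2 as well. The acid must also become the aryl ketone.
- Comparison: the chemistry is ionic throughout, set against the metal-mediated C–H functionalisation of step 5.

Key step: step 5

Assumption: the face of 14 to which a given antipode of the phosphoric acid sends hydride cannot be predicted with certainty for this ring-fused quinone methide; in step 8 whichever antipode delivers the (1S)-indene is to be used.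

## Steps

Step 1
Reactants: 1 1,3-dimethoxybenzene; 2 3,5-dimethoxybenzoyl chloride
Product: 4 (2-hydroxy-4-methoxyphenyl)(3,5-dimethoxyphenyl)methanone, via 2,4,3',5'-tetramethoxybenzophenone 3 (not isolated)
Conditions: AlCl3 (2.5 equiv), CH2Cl2, 0 °C → 40 °C; then 1 M HCl
Reagents that add atoms: none
Why: Friedel–Crafts acylation should occur at the position of 1 that is para to one methoxy group and ortho to the other; the aluminium chelate between the new carbonyl and the ortho methoxy group of 3 is then cleaved by chloride (chelation-controlled O-demethylation), leaving the other three methyl ethers intact.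

Step 2
Reactants: 4 (2-hydroxy-4-methoxyphenyl)(3,5-dimethoxyphenyl)methanone
Product: 5 (3,5-dimethoxyphenyl){4-methoxy-2-[(triisopropylsilyl)oxy]phenyl}methanone
Conditions: TIPSOTf, 2,6-lutidine, CH2Cl2, 0 °C → rt
Reagents that add atoms: triisopropylsilyl trifluoromethanesulfonate, CC(C)[Si](C(C)C)(C(C)C)OS(=O)(=O)C(F)(F)F
Why: O-silylation of a phenol; the silyl triflate should overcome the hydrogen bond to the carbonyl, and the bulky aryl silyl ether should survive the hot, weakly Lewis-acidic key step, keep the phenol from chelating rhodium, and leave with fluoride.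

Step 3
Reactants: 6 1-ethynyl-4-methoxybenzene (4-ethynylanisole); 7 4-methoxybenzaldehyde
Product: 9 1,3-bis(4-methoxyphenyl)prop-2-yn-1-ol (racemic), via lithium (4-methoxyphenyl)acetylide 8 (not isolated)
Conditions: n-BuLi, THF, −78 °C; then 7, −78 → 0 °C; H2O
Reagents that add atoms: none
Why: Deprotonation of the terminal alkyne and 1,2-addition of the lithium acetylide to the aldehyde (acetylide addition); the carbinol centre is formed racemic, which does not matter because it becomes a ketone in step 7.

Step 4
Reactants: 9 1,3-bis(4-methoxyphenyl)prop-2-yn-1-ol
Product: 10 tert-butyl{[1,3-bis(4-methoxyphenyl)prop-2-yn-1-yl]oxy}dimethylsilane (racemic)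
Conditions: TBSCl, imidazole, DMF, rt
Reagents that add atoms: tert-butyldimethylsilyl chloride, CC(C)(C)[Si](C)(C)Cl
Why: Standard silylation of a secondary alcohol; the silyl ether removes hydroxyl coordination to rhodium and slows ionisation of the 4-methoxybenzylic propargylic position.

Step 5
Reactants: 5 (3,5-dimethoxyphenyl){4-methoxy-2-[(triisopropylsilyl)oxy]phenyl}methanone; 10 tert-butyl{[1,3-bis(4-methoxyphenyl)prop-2-yn-1-yl]oxy}dimethylsilane
Product: 11 3-{[(tert-butyldimethylsilyl)oxy](4-methoxyphenyl)methyl}-1-(3,5-dimethoxyphenyl)-5-methoxy-2-(4-methoxyphenyl)-7-[(triisopropylsilyl)oxy]-1H-inden-1-ol (racemic, both diastereomers)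
Conditions: [Cp*RhCl2]2 (2.5 mol%), AgSbF6 (10 mol%), Cu(OAc)2 (50 mol%), PhCl, 110 °C, Ar
Reagents that add atoms: none
Why: The closest known reaction type is the Cp*Rh-catalysed (trivalent rhodium) C–H activation and carbocyclisation of aryl ketones with internal alkynes to 1H-inden-1-ols, a redox-neutral formal (3+2) annulation. AgSbF6 removes chloride from [Cp*RhCl2]2, the cationic rhodium binds the carbonyl oxygen of 5, and acetate-assisted concerted metalation–deprotonation at C7a–H gives a five-membered rhodacycle. Alkyne 10 then inserts into the Rh–C7a bond (bond C7a–C1) and the alkenyl–rhodium adds to the coordinated ketone (bond C2–C3); acetic acid frees 11 from the rhodium alkoxide with no change of oxidation state at the metal. The five-membered ring closes in this carbonyl addition, a 5-exo-trig attack of C2 on C3. The tertiary carbinol C3 forms without control and gives diastereomers with the racemic silyloxy carbon, which is harmless because that carbon becomes a ketone in step 7 and C3 becomes planar in step 8. Site selectivity should follow from the substrate: C7a–H is the only ortho C–H of ring A, whereas both ortho C–H bonds of the 3,5-dimethoxyphenyl ring lie between the carbonyl-bearing carbon and a methoxy group and are poor sites for the bulky Cp*Rh fragment. Insertion regiochemistry is also required: the aryl-substituted alkyne carbon should end on rhodium, as is the rule for aryl–alkyl alkynes, and the silyl ether removes the hydroxyl coordination that would steer rhodium to the propargylic side and open a β-oxygen elimination. Because 5 has no α-hydrogen, the indenol cannot dehydrate to a fulvene.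

Step 6
Reactants: 11 the doubly silylated indenol of step 5
Product: 12 1-(3,5-dimethoxyphenyl)-3-[hydroxy(4-methoxyphenyl)methyl]-5-methoxy-2-(4-methoxyphenyl)-1H-indene-1,7-diol (racemic, both diastereomers)
Conditions: TBAF (3 equiv), THF, 0 °C → rt
Reagents that add atoms: none
Why: Fluoride-mediated desilylation should cleave the aryl and the secondary alkyl silyl ether in one operation; no acid is present, so neither the tertiary indenol nor the 4-methoxybenzylic carbinol ionises, and no stereocentre of consequence exists yet.

Step 7
Reactants: 12 1-(3,5-dimethoxyphenyl)-3-[hydroxy(4-methoxyphenyl)methyl]-5-methoxy-2-(4-methoxyphenyl)-1H-indene-1,7-diol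
Product: 13 [1-(3,5-dimethoxyphenyl)-1,7-dihydroxy-5-methoxy-2-(4-methoxyphenyl)-1H-inden-3-yl](4-methoxyphenyl)methanone (racemic)
Conditions: activated MnO2 (excess), CH2Cl2, rt
Reagents that add atoms: none
Why: Manganese dioxide oxidation is selective for the allylic and benzylic secondary alcohol; the tertiary alcohol cannot be oxidised and the phenol should be left at room temperature. Both diastereomers of 12 converge on one racemate.

Step 8
Reactants: 13 [1-(3,5-dimethoxyphenyl)-1,7-dihydroxy-5-methoxy-2-(4-methoxyphenyl)-1H-inden-3-yl](4-methoxyphenyl)methanone
Product: 15 [(1S)-1-(3,5-dimethoxyphenyl)-7-hydroxy-5-methoxy-2-(4-methoxyphenyl)-1H-inden-3-yl](4-methoxyphenyl)methanone, via ortho-quinone methide 14 (not isolated)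
Conditions: 3,3'-bis(2,4,6-triisopropylphenyl)-1,1'-binaphthyl-2,2'-diyl hydrogen phosphate (10 mol%, the enantiomer that gives (1S)-15), Hantzsch ester (diethyl 2,6-dimethyl-1,4-dihydropyridine-3,5-dicarboxylate, 1.3 equiv), 4 Å MS, CH2Cl2, 0 °C → rt; short plug filtration, used at once
Reagents that add atoms: none
Why: Acid-catalysed dehydration of the ortho-hydroxybenzylic tertiary alcohol gives 14, and the chiral phosphate, hydrogen-bonded to the quinone methide oxygen and to the N–H of the dihydropyridine, should deliver hydride to one face of C3 (organocatalytic asymmetric transfer hydrogenation of an ortho-quinone methide formed in situ). Attack at C3 restores the aromaticity of ring A, and the ring locks the methide geometry, so the catalyst alone sets C3 (S in 15, the spatial arrangement of C3 in the target).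

Step 9
Reactants: 15 [(1S)-1-(3,5-dimethoxyphenyl)-7-hydroxy-5-methoxy-2-(4-methoxyphenyl)-1H-inden-3-yl](4-methoxyphenyl)methanone
Product: 16 [(1R,2R,3R)-3-(3,5-dimethoxyphenyl)-4-hydroxy-6-methoxy-2-(4-methoxyphenyl)-2,3-dihydro-1H-inden-1-yl](4-methoxyphenyl)methanone
Conditions: H2 (1–4 bar), 10% Pd/C, EtOAc, rt
Reagents that add atoms: none
Why: Heterogeneous catalytic hydrogenation adds both hydrogens syn to the C1=C2 bond from the face opposite the C3 aryl group (substrate control), so the aroyl and anisyl groups end cis to each other and to the C3 aryl group. The neutral medium spares the acidic C3–H of 15 and the epimerisable C1 of 16.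

Step 10
Reactants: 16 [(1R,2R,3R)-3-(3,5-dimethoxyphenyl)-4-hydroxy-6-methoxy-2-(4-methoxyphenyl)-2,3-dihydro-1H-inden-1-yl](4-methoxyphenyl)methanone
Product: 17 [(1R,2R,3R)-3-(3,5-dihydroxyphenyl)-4,6-dihydroxy-2-(4-hydroxyphenyl)-2,3-dihydro-1H-inden-1-yl](4-hydroxyphenyl)methanone
Conditions: BBr3 (15 equiv), CH2Cl2, −78 → 0 °C; ice-water
Reagents that add atoms: none
Why: Lewis-acid cleavage of the five aryl methyl ethers (boron tribromide demethylation); low temperature and an acidic, base-free quench are chosen to keep the C1 centre from enolising.

## Compound list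

1 | 1,3-dimethoxybenzene | COc1cccc(OC)c1 | starting material
2 | 3,5-dimethoxybenzoyl chloride | COc1cc(OC)cc(C(Cl)=O)c1 | starting material
3 | (2,4-dimethoxyphenyl)(3,5-dimethoxyphenyl)methanone (2,4,3',5'-tetramethoxybenzophenone) | COc1ccc(C(=O)c2cc(OC)cc(OC)c2)c(OC)c1 | intermediate (not isolated)
4 | (2-hydroxy-4-methoxyphenyl)(3,5-dimethoxyphenyl)methanone | COc1ccc(C(=O)c2cc(OC)cc(OC)c2)c(O)c1 | intermediate
5 | (3,5-dimethoxyphenyl){4-methoxy-2-[(triisopropylsilyl)oxy]phenyl}methanone | COc1ccc(C(=O)c2cc(OC)cc(OC)c2)c(O[Si](C(C)C)(C(C)C)C(C)C)c1 | intermediate
6 | 1-ethynyl-4-methoxybenzene | COc1ccc(C#C)cc1 | starting material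
7 | 4-methoxybenzaldehyde | COc1ccc(C=O)cc1 | starting material
8 | lithium (4-methoxyphenyl)acetylide | [Li]C#Cc1ccc(OC)cc1 | intermediate (not isolated)
9 | 1,3-bis(4-methoxyphenyl)prop-2-yn-1-ol, racemic | COc1ccc(cc1)C#CC(O)c1ccc(OC)cc1 | intermediate
10 | tert-butyl{[1,3-bis(4-methoxyphenyl)prop-2-yn-1-yl]oxy}dimethylsilane, racemic | COc1ccc(cc1)C#CC(O[Si](C)(C)C(C)(C)C)c1ccc(OC)cc1 | intermediate
11 | 3-{[(tert-butyldimethylsilyl)oxy](4-methoxyphenyl)methyl}-1-(3,5-dimethoxyphenyl)-5-methoxy-2-(4-methoxyphenyl)-7-[(triisopropylsilyl)oxy]-1H-inden-1-ol, racemic, both diastereomers | CC(C)(C)[Si](C)(C)OC(c1ccc(OC)cc1)C1=C(c2ccc(OC)cc2)C(O)(c2cc(OC)cc(OC)c2)c2c(O[Si](C(C)C)(C(C)C)C(C)C)cc(OC)cc21 | intermediate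
12 | 1-(3,5-dimethoxyphenyl)-3-[hydroxy(4-methoxyphenyl)methyl]-5-methoxy-2-(4-methoxyphenyl)-1H-indene-1,7-diol, racemic, both diastereomers | OC(c1ccc(OC)cc1)C1=C(c2ccc(OC)cc2)C(O)(c2cc(OC)cc(OC)c2)c2c(O)cc(OC)cc21 | intermediate
13 | [1-(3,5-dimethoxyphenyl)-1,7-dihydroxy-5-methoxy-2-(4-methoxyphenyl)-1H-inden-3-yl](4-methoxyphenyl)methanone, racemic | O=C(c1ccc(OC)cc1)C1=C(c2ccc(OC)cc2)C(O)(c2cc(OC)cc(OC)c2)c2c(O)cc(OC)cc21 | intermediate
14 | 1-(3,5-dimethoxyphenyl)-5-methoxy-3-(4-methoxybenzoyl)-2-(4-methoxyphenyl)-7H-inden-7-one (ortho-quinone methide) | O=C(c1ccc(OC)cc1)C1=C(c2ccc(OC)cc2)C(c2cc(OC)cc(OC)c2)=C2C(=O)C=C(OC)C=C12 | intermediate (not isolated)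
15 | [(1S)-1-(3,5-dimethoxyphenyl)-7-hydroxy-5-methoxy-2-(4-methoxyphenyl)-1H-inden-3-yl](4-methoxyphenyl)methanone | O=C(c1ccc(OC)cc1)C1=C(c2ccc(OC)cc2)[C@H](c2cc(OC)cc(OC)c2)c2c(O)cc(OC)cc21 | intermediate
16 | [(1R,2R,3R)-3-(3,5-dimethoxyphenyl)-4-hydroxy-6-methoxy-2-(4-methoxyphenyl)-2,3-dihydro-1H-inden-1-yl](4-methoxyphenyl)methanone | O=C(c1ccc(OC)cc1)[C@H]1c2cc(OC)cc(O)c2[C@@H](c2cc(OC)cc(OC)c2)[C@H]1c1ccc(OC)cc1 | intermediate
17 | [(1R,2R,3R)-3-(3,5-dihydroxyphenyl)-4,6-dihydroxy-2-(4-hydroxyphenyl)-2,3-dihydro-1H-inden-1-yl](4-hydroxyphenyl)methanone | O=C(c1ccc(O)cc1)[C@H]1c2cc(O)cc(O)c2[C@@H](c2cc(O)cc(O)c2)[C@H]1c1ccc(O)cc1 | target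

## Step count and least certain steps

Total step count: 10. Longest linear sequence: 8 steps (steps 1, 2, 5, 6, 7, 8, 9, 10; the alkyne branch, steps 3 and 4, joins at step 5 and is equally long).

Step 5 (key step). The process most likely to fail is alkyne insertion: the carbon that must bond to C7a carries a branched silyloxybenzyl group, so steric repulsion with the arene works against the electronic preference for placing the aryl-bearing carbon on rhodium. The result could be slow insertion, eroded regioselectivity, or protonation of the alkenyl–rhodium before it adds to the hindered ketone. The fallback sets out from 6 and comes back to the route at 12. Lithiation of 6 and addition to paraformaldehyde would give 3-(4-methoxyphenyl)prop-2-yn-1-ol F1, which TBSCl and imidazole would convert into tert-butyl{[3-(4-methoxyphenyl)prop-2-yn-1-yl]oxy}dimethylsilane F2. This aryl–primary-alkyl alkyne belongs to the class for which the insertion sense is established. The same annulation with 5 should therefore give 3-{[(tert-butyldimethylsilyl)oxy]methyl}-1-(3,5-dimethoxyphenyl)-5-methoxy-2-(4-methoxyphenyl)-7-[(triisopropylsilyl)oxy]-1H-inden-1-ol F3. TBAF would free 1-(3,5-dimethoxyphenyl)-3-(hydroxymethyl)-5-methoxy-2-(4-methoxyphenyl)-1H-indene-1,7-diol F4. MnO2 would oxidise the primary allylic alcohol to 1-(3,5-dimethoxyphenyl)-1,7-dihydroxy-5-methoxy-2-(4-methoxyphenyl)-1H-indene-3-carbaldehyde F5, and excess 4-MeOC6H4MgBr would add 1,2 to the aldehyde (Grignard addition) to give 12.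

Step 8. Three processes threaten it: slow ionisation, because the carbinol carbon carries a vinyl group deactivated by the ketone; loss of enantiopurity by acid-promoted dienolisation of 15, whose C3–H is doubly benzylic and vinylogously α to the ketone; and hydride delivery to C1 instead of C3. The fallback sets out from 11 and comes back at 15, reducing before oxidising. One equivalent of TBAF at −40 °C should cleave only the aryl silyl ether and give 3-{[(tert-butyldimethylsilyl)oxy](4-methoxyphenyl)methyl}-1-(3,5-dimethoxyphenyl)-5-methoxy-2-(4-methoxyphenyl)-1H-indene-1,7-diol F6. The same phosphoric acid (in the enantiomer that leads to the 1S series) and Hantzsch ester would reduce its more electron-rich quinone methide to (1S)-3-{[(tert-butyldimethylsilyl)oxy](4-methoxyphenyl)methyl}-1-(3,5-dimethoxyphenyl)-5-methoxy-2-(4-methoxyphenyl)-1H-inden-7-ol F7, as both epimers at the silyloxy carbon and not enolisable. Non-basic fluoride (Et3N·3HF, MeCN) would give (1S)-1-(3,5-dimethoxyphenyl)-3-[hydroxy(4-methoxyphenyl)methyl]-5-methoxy-2-(4-methoxyphenyl)-1H-inden-7-ol F8, and MnO2 would oxidise it to 15 immediately before step 9. The price is one more step and a stereocentre on the side chain that may disturb the catalyst's face selection for one epimer.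

Step 9. Migration of the alkene from C1=C2 to C2=C3 on the palladium surface would erase C3 before reduction; the tetrasubstituted alkene may also react slowly, which invites over-reduction of the aryl ketone. The fallback sets out from 15 and comes back at 16, replacing surface hydrogenation by polar conjugate reduction. [(Ph3P)CuH]6 (monovalent copper hydride, excess to allow for the phenol) in toluene/THF should deliver hydride to C2 anti to the C3 aryl group, and the enolate would then be protonated at C1 at low temperature from the face opposite the two aryl groups, which again gives the all-cis ketone. No new compound is made on this path (F0).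

Step 10. Enolisation of the boron-complexed ketone would epimerise C1 toward the more stable trans arrangement. The fallback sets out from 15 and comes back at 17 by reversing the order of the last two steps. BBr3 on 15 would give [(1S)-1-(3,5-dihydroxyphenyl)-5,7-dihydroxy-2-(4-hydroxyphenyl)-1H-inden-3-yl](4-hydroxyphenyl)methanone F9, and hydrogenation (H2, 10% Pd/C, EtOAc/MeOH) would then create C1 and C2 last, under neutral conditions, giving 17. The cost is that the acidic C3–H of the enone is exposed to the Lewis acid, so enantiopurity would have to be monitored at F9.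

## Further compounds

F1 | step 5 | 3-(4-methoxyphenyl)prop-2-yn-1-ol | COc1ccc(cc1)C#CCO
F2 | step 5 | tert-butyl{[3-(4-methoxyphenyl)prop-2-yn-1-yl]oxy}dimethylsilane | COc1ccc(cc1)C#CCO[Si](C)(C)C(C)(C)C
F3 | step 5 | 3-{[(tert-butyldimethylsilyl)oxy]methyl}-1-(3,5-dimethoxyphenyl)-5-methoxy-2-(4-methoxyphenyl)-7-[(triisopropylsilyl)oxy]-1H-inden-1-ol, racemic | CC(C)(C)[Si](C)(C)OCC1=C(c2ccc(OC)cc2)C(O)(c2cc(OC)cc(OC)c2)c2c(O[Si](C(C)C)(C(C)C)C(C)C)cc(OC)cc21
F4 | step 5 | 1-(3,5-dimethoxyphenyl)-3-(hydroxymethyl)-5-methoxy-2-(4-methoxyphenyl)-1H-indene-1,7-diol, racemic | OCC1=C(c2ccc(OC)cc2)C(O)(c2cc(OC)cc(OC)c2)c2c(O)cc(OC)cc21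
F5 | step 5 | 1-(3,5-dimethoxyphenyl)-1,7-dihydroxy-5-methoxy-2-(4-methoxyphenyl)-1H-indene-3-carbaldehyde, racemic | O=CC1=C(c2ccc(OC)cc2)C(O)(c2cc(OC)cc(OC)c2)c2c(O)cc(OC)cc21
F6 | step 8 | 3-{[(tert-butyldimethylsilyl)oxy](4-methoxyphenyl)methyl}-1-(3,5-dimethoxyphenyl)-5-methoxy-2-(4-methoxyphenyl)-1H-indene-1,7-diol, racemic, both diastereomers | CC(C)(C)[Si](C)(C)OC(c1ccc(OC)cc1)C1=C(c2ccc(OC)cc2)C(O)(c2cc(OC)cc(OC)c2)c2c(O)cc(OC)cc21
F7 | step 8 | (1S)-3-{[(tert-butyldimethylsilyl)oxy](4-methoxyphenyl)methyl}-1-(3,5-dimethoxyphenyl)-5-methoxy-2-(4-methoxyphenyl)-1H-inden-7-ol, both epimers at the silyloxy carbon | CC(C)(C)[Si](C)(C)OC(c1ccc(OC)cc1)C1=C(c2ccc(OC)cc2)[C@H](c2cc(OC)cc(OC)c2)c2c(O)cc(OC)cc21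
F8 | step 8 | (1S)-1-(3,5-dimethoxyphenyl)-3-[hydroxy(4-methoxyphenyl)methyl]-5-methoxy-2-(4-methoxyphenyl)-1H-inden-7-ol, both epimers at the carbinol carbon | OC(c1ccc(OC)cc1)C1=C(c2ccc(OC)cc2)[C@H](c2cc(OC)cc(OC)c2)c2c(O)cc(OC)cc21
F0 | step 9 | none | none
F9 | step 10 | [(1S)-1-(3,5-dihydroxyphenyl)-5,7-dihydroxy-2-(4-hydroxyphenyl)-1H-inden-3-yl](4-hydroxyphenyl)methanone | O=C(c1ccc(O)cc1)C1=C(c2ccc(O)cc2)[C@H](c2cc(O)cc(O)c2)c2c(O)cc(O)cc21
A1 | alternative 1 | (3R)-3-(3,5-dimethoxyphenyl)-4,6-dimethoxy-2,3-dihydro-1H-inden-1-one | O=C1c2cc(OC)cc(OC)c2[C@@H](c2cc(OC)cc(OC)c2)C1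
A2 | alternative 1 | 2-[1-(3,5-dimethoxyphenyl)ethenyl]-3,5-dimethoxybenzaldehyde | O=Cc1cc(OC)cc(OC)c1C(=C)c1cc(OC)cc(OC)c1
A3 | alternative 2 | 3-(3,5-dimethoxyphenyl)-4,6-dimethoxy-2-(4-methoxyphenyl)-1H-indene-1-carboxylic acid, racemic | OC(=O)C1c2cc(OC)cc(OC)c2C(c2cc(OC)cc(OC)c2)=C1c1ccc(OC)cc1
A4 | alternative 2 | 2-diazo-4-(3,5-dimethoxyphenyl)-5,7-dimethoxy-3-(4-methoxyphenyl)naphthalen-1(2H)-one | O=C1C(=[N+]=[N-])C(c2ccc(OC)cc2)=C(c2cc(OC)cc(OC)c2)c2c(OC)cc(OC)cc12
A5 | alternative 3 | (3R,4R,5R)-3,5-bis(3,5-dimethoxyphenyl)-4-(4-methoxyphenyl)oxolan-2-one (3,4-trans, 4,5-cis) | O=C1O[C@@H](c2cc(OC)cc(OC)c2)[C@@H](c2ccc(OC)cc2)[C@@H]1c1cc(OC)cc(OC)c1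
A6 | alternative 3 | (3,5-dimethoxyphenyl)acetic acid | COc1cc(CC(O)=O)cc(OC)c1
A7 | alternative 3 | (2S,3S)-2-(3,5-dimethoxyphenyl)-3-(4-methoxyphenyl)oxirane | O1[C@@H](c2cc(OC)cc(OC)c2)[C@@H]1c1ccc(OC)cc1
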